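**Retrosynthetic overview**
1. Gardenin E is cut at the C2–C1' bond between ring C and ring B. C2 is the β-carbon of the C2=C3–C4=O enone of ring C, and C1' is the only carbon of the mirror-symmetric ring B (3',5'-dioxygenated, 4'-methoxy) that has no ortho substituent.
2. In the forward sense, the ring B arylboronic acid 15 arylates the C2–H of the preformed 5-O-MOM chromone 11 (oxidative Heck), and acid then removes all three MOM ethers.
3. Chromone 11 comes from 1,2,3-trimethoxybenzene by way of pentamethoxybenzene, acylation to the ortho-hydroxyacetophenone, enaminone closure of ring C, chelation-controlled 5-O-demethylation and MOM protection.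
4. Boronic acid 15 comes from 2-methoxyresorcinol by bis-MOM protection, sterically controlled iridium C–H borylation at the future C1', and cleavage of the pinacol ester.
5. Ring order: rings A and B are the starting benzenes, ring C is closed in step 4, and the key step joins ring B without closing a ring.

Key step: step 10

Remark on the chemistry: acetyl chloride and N,N-dimethylformamide dimethyl acetal supply ring C carbons (C4 with C3, and C2) and are numbered as starting materials; boronic acid 15 may contain some of its boroxine, which should react in the same way.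

**Route**

Step 1
Reactants: 1 1,2,3-trimethoxybenzene
Product: 2 1,5-dibromo-2,3,4-trimethoxybenzene
Conditions: NBS (2.2 equiv), MeCN, 0 °C to rt
Reagents that add atoms: N-bromosuccinimide, O=C1CCC(=O)N1Br
Why: Electrophilic aromatic bromination, in which each outer methoxy group activates its ortho and para carbons, so the two bromines should enter C4 and C6 and not C5, which only the twisted central methoxy group activates.

Step 2
Reactants: 2 1,5-dibromo-2,3,4-trimethoxybenzene
Product: 3 pentamethoxybenzene
Conditions: NaOMe (25% in MeOH, 6 equiv), CuBr (20 mol%), DMF, 110 °C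
Reagents that add atoms: sodium methoxide (NaOMe), [Na+].[O-]C
Why: Copper-catalysed Ullmann-type methoxylation of aryl bromides, a standard way to turn bromo(methoxy)arenes into polymethoxybenzenes, should replace both bromines because methoxide in large excess is the only competent nucleophile.

Step 3
Reactants: 3 pentamethoxybenzene; 4 acetyl chloride
Product: 6 1-(2-hydroxy-3,4,5,6-tetramethoxyphenyl)ethanone, via pentamethoxyacetophenone 5 (not isolated)
Conditions: AcCl (1.2 equiv), AlCl3 (2.2 equiv), CH2Cl2, 0 °C to rt; then ice/aq. HCl
Reagents that add atoms: none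
Why: Friedel–Crafts acylation occurs at the only unsubstituted carbon of the very electron-rich arene, and AlCl3 held in a six-membered chelate between the new ketone oxygen and one ortho methoxy oxygen then cleaves that methyl ether (chelation-controlled ortho-demethylation), the resulting aluminium phenoxide chelate slowing cleavage of the second ortho ether.

Step 4
Reactants: 6 1-(2-hydroxy-3,4,5,6-tetramethoxyphenyl)ethanone; 7 N,N-dimethylformamide dimethyl acetal
Product: 9 5,6,7,8-tetramethoxy-4H-chromen-4-one, via enaminone 8 (not isolated)
Conditions: DMF-DMA (3 equiv), toluene, 100 °C; evaporate; conc. HCl, CH2Cl2, rt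
Reagents that add atoms: none
Why: Condensation of the methyl ketone with the amide acetal gives the β-(dimethylamino)enone, and acid then drives conjugate addition of the ortho phenol to the enaminone carbon followed by loss of dimethylamine (addition–elimination, 6-endo closure of ring C), the standard enaminone route to 2,3-unsubstituted chromones.

Step 5
Reactants: 9 5,6,7,8-tetramethoxy-4H-chromen-4-one
Product: 10 5-hydroxy-6,7,8-trimethoxy-4H-chromen-4-one
Conditions: BCl3 (1 M in CH2Cl2, 1.5 equiv), CH2Cl2, −78 to 0 °C; then aq. NaHCO3
Reagents that add atoms: none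
Why: BCl3 bridges the C4 carbonyl oxygen and the peri C5 methoxy oxygen in a six-membered chelate, so chloride should remove only that methyl group (chelation-controlled selective 5-O-demethylation of 5-methoxychromones), while the methoxy groups at C6 to C8 cannot chelate and stay.

Step 6
Reactants: 10 5-hydroxy-6,7,8-trimethoxy-4H-chromen-4-one
Product: 11 6,7,8-trimethoxy-5-(methoxymethoxy)-4H-chromen-4-one
Conditions: NaH (1.3 equiv), MOMCl (1.5 equiv), DMF, 0 °C to rt
Reagents that add atoms: chloromethyl methyl ether (MOMCl), COCCl
Why: Williamson-type O-alkylation, in which NaH converts the hydrogen-bonded peri phenol fully into its phenoxide and the highly reactive α-chloro ether then alkylates that oxygen at low temperature without opening the pyranone ring.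

Step 7
Reactants: 12 2-methoxybenzene-1,3-diol (2-methoxyresorcinol)
Product: 13 2-methoxy-1,3-bis(methoxymethoxy)benzene
Conditions: MOMCl (2.6 equiv), i-Pr2NEt (3.5 equiv), CH2Cl2, 0 °C to rt
Reagents that add atoms: chloromethyl methyl ether (MOMCl), COCCl
Why: Standard MOM protection by O-alkylation of both phenols with the α-chloro ether under amine base, both hydroxyl groups being accessible beside the single methoxy group.

Step 8
Reactants: 13 2-methoxy-1,3-bis(methoxymethoxy)benzene
Product: 14 2-[4-methoxy-3,5-bis(methoxymethoxy)phenyl]-4,4,5,5-tetramethyl-1,3,2-dioxaborolane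
Conditions: B2pin2 (1.0 equiv), [Ir(OMe)(cod)]2 (1.5 mol%), 4,4'-di-tert-butyl-2,2'-bipyridine (3 mol%), THF, 80 °C
Reagents that add atoms: bis(pinacolato)diboron (B2pin2), CC1(C)OB(OC1(C)C)B1OC(C)(C)C(C)(C)O1
Why: Iridium-catalysed aromatic C–H borylation with a bipyridine ligand is governed by sterics, so boron should enter C5, the only C–H without an ortho substituent and the future C1', and not C4 or C6 beside the MOM ethers.

Step 9
Reactants: 14 2-[4-methoxy-3,5-bis(methoxymethoxy)phenyl]-4,4,5,5-tetramethyl-1,3,2-dioxaborolane
Product: 15 [4-methoxy-3,5-bis(methoxymethoxy)phenyl]boronic acid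
Conditions: NaIO4 (3 equiv), NH4OAc (3 equiv), acetone/H2O (1:1), rt
Reagents that add atoms: water, O
Why: Oxidative cleavage of the pinacol ester, in which water hydrolyses the boronate reversibly and periodate destroys the released pinacol by glycol cleavage to acetone, pulling the equilibrium to the free boronic acid at a near-neutral pH that the MOM ethers tolerate.

Step 10
Reactants: 11 6,7,8-trimethoxy-5-(methoxymethoxy)-4H-chromen-4-one; 15 [4-methoxy-3,5-bis(methoxymethoxy)phenyl]boronic acid (2.0 equiv)
Product: 16 6,7,8-trimethoxy-2-[4-methoxy-3,5-bis(methoxymethoxy)phenyl]-5-(methoxymethoxy)-4H-chromen-4-one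
Conditions: Pd(OAc)2 (10 mol%), 2,2'-bipyridine (12 mol%), O2 (1 atm), DMSO, 80 °C
Reagents that add atoms: none
Why: The aryl group is transferred from boron to bipyridine-ligated divalent palladium, and the aryl–palladium bond adds syn across C2=C3 with the aryl group going to the electrophilic β-carbon C2 and palladium to C3, next to the C4 carbonyl. The C3-bound palladium enolate can pass through its oxygen-bound form to the other face, which brings palladium syn to the C2 hydrogen, so β-hydride elimination restores the C2=C3 double bond and oxygen returns the zerovalent palladium to divalent palladium. The closest known reaction type is the oxidative (boron) Heck arylation of chromones and other cyclic enones with arylboronic acids. No ring is closed and no stereocentre is created, so no mode of closure and no controlling element are involved. The step needs C2 over C3 arylation and flavone over flavanone: the enone polarity and the free C2–H secure the first, and the base-free aerobic medium favours elimination over protonation of the palladium enolate, while any flavanone that forms should be dehydrogenated by the same Pd(OAc)2/O2/DMSO system. The boronic acid has no ortho substituent, so transmetalation and insertion are unhindered, and the MOM ethers should tolerate the acetic acid and boric acid released.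

Step 11
Reactants: 16 6,7,8-trimethoxy-2-[4-methoxy-3,5-bis(methoxymethoxy)phenyl]-5-(methoxymethoxy)-4H-chromen-4-one
Product: 17 Gardenin E
Conditions: HCl (3 M in MeOH), THF/MeOH, 40 °C
Reagents that add atoms: none
Why: Acid-catalysed solvolysis of the three MOM acetals through oxocarbenium ions that methanol traps as dimethoxymethane should free the 5-, 3'- and 5'-hydroxyl groups, while the aryl methyl ethers and the flavone core are inert to methanolic HCl at this temperature.

**Compound list**
1 | 1,2,3-trimethoxybenzene | COc1cccc(OC)c1OC | starting material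
2 | 1,5-dibromo-2,3,4-trimethoxybenzene | COc1c(Br)cc(Br)c(OC)c1OC | intermediate
3 | pentamethoxybenzene | COc1cc(OC)c(OC)c(OC)c1OC | intermediate
4 | acetyl chloride | CC(=O)Cl | starting material
5 | 1-(2,3,4,5,6-pentamethoxyphenyl)ethanone (not isolated) | CC(=O)c1c(OC)c(OC)c(OC)c(OC)c1OC | intermediate
6 | 1-(2-hydroxy-3,4,5,6-tetramethoxyphenyl)ethanone | CC(=O)c1c(O)c(OC)c(OC)c(OC)c1OC | intermediate
7 | N,N-dimethylformamide dimethyl acetal | COC(OC)N(C)C | starting material
8 | (E)-3-(dimethylamino)-1-(2-hydroxy-3,4,5,6-tetramethoxyphenyl)prop-2-en-1-one (not isolated) | CN(C)/C=C/C(=O)c1c(O)c(OC)c(OC)c(OC)c1OC | intermediate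
9 | 5,6,7,8-tetramethoxy-4H-chromen-4-one | COc1c(OC)c(OC)c2occc(=O)c2c1OC | intermediate
10 | 5-hydroxy-6,7,8-trimethoxy-4H-chromen-4-one | COc1c(OC)c(OC)c2occc(=O)c2c1O | intermediate
11 | 6,7,8-trimethoxy-5-(methoxymethoxy)-4H-chromen-4-one | COCOc1c(OC)c(OC)c(OC)c2occc(=O)c12 | intermediate
12 | 2-methoxybenzene-1,3-diol (2-methoxyresorcinol) | COc1c(O)cccc1O | starting material
13 | 2-methoxy-1,3-bis(methoxymethoxy)benzene | COCOc1cccc(OCOC)c1OC | intermediate
14 | 2-[4-methoxy-3,5-bis(methoxymethoxy)phenyl]-4,4,5,5-tetramethyl-1,3,2-dioxaborolane | COCOc1cc(B2OC(C)(C)C(C)(C)O2)cc(OCOC)c1OC | intermediate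
15 | [4-methoxy-3,5-bis(methoxymethoxy)phenyl]boronic acid | COc1c(OCOC)cc(B(O)O)cc1OCOC | intermediate
16 | 6,7,8-trimethoxy-2-[4-methoxy-3,5-bis(methoxymethoxy)phenyl]-5-(methoxymethoxy)-4H-chromen-4-one | COCOc1c(OC)c(OC)c(OC)c2oc(-c3cc(OCOC)c(OC)c(OCOC)c3)cc(=O)c12 | intermediate
17 | Gardenin E, 2-(3,5-dihydroxy-4-methoxyphenyl)-5-hydroxy-6,7,8-trimethoxy-4H-chromen-4-one | COc1c(O)cc(-c2cc(=O)c3c(O)c(OC)c(OC)c(OC)c3o2)cc1O | target

**Step count**
Total: 11 steps. Longest linear sequence: 8 steps (steps 1 to 6, 10 and 11, from 1,2,3-trimethoxybenzene). The ring B branch (steps 7 to 9) joins at step 10.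

**Steps most likely to fail, with fallbacks**

Step 10. The electron-rich chromone may undergo carbopalladation slowly, the C3 palladium enolate may be protonated faster than it eliminates, and the boronic acid may be consumed by oxidative homocoupling, oxidation to the phenol or protodeboronation. The fallback reverses the polarity of the same C2–C1' bond and uses known chromone zincation and Negishi coupling; it sets out from 11 and 15 and comes back at 16. Boronic acid 15 would be converted by ipso-iododeboronation (N-iodosuccinimide, MeCN, rt) into 5-iodo-2-methoxy-1,3-bis(methoxymethoxy)benzene F1. Chromone 11 would be metalated at C2 with TMP2Zn·2MgCl2·2LiCl (THF, −30 to 25 °C), the magnesium chloride bound to the C4 carbonyl acidifying the C2–H, to give bis[6,7,8-trimethoxy-5-(methoxymethoxy)-4-oxo-4H-chromen-2-yl]zinc F2, which is not isolated. Negishi coupling of F2 with F1 (Pd(PPh3)4, 5 mol%, THF, 50 °C) should then deliver 16.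

Step 3. AlCl3 may cleave a second ortho methyl ether or other methoxy groups, or the ortho-demethylation may stop short and give a mixture. The fallback separates acylation from demethylation; it sets out from 3 and comes back at 6. The single ring hydrogen of 3, flanked by two methoxy groups, would be removed by n-BuLi (THF, 0 °C, directed ortho-metalation) to give 2,3,4,5,6-pentamethoxyphenyllithium F3, which is not isolated. Quenching F3 with N-methoxy-N-methylacetamide (−78 °C to rt) should give ketone 5, now isolated. BCl3 (1.0 equiv, CH2Cl2, −78 °C) would then cleave one ortho methyl ether under chelation control to give 6.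

Step 2. Bromine may be lost reductively (hydrodebromination), and the second substitution may stall as the ring becomes more electron-rich. The fallback introduces the two oxygens through boron; it sets out from 2 and comes back at 3. Double Miyaura borylation of 2 (B2pin2, Pd(dppf)Cl2, KOAc, dioxane, 90 °C) would give 2,2'-(4,5,6-trimethoxy-1,3-phenylene)bis(4,4,5,5-tetramethyl-1,3,2-dioxaborolane) F4. Oxidation of both C–B bonds (H2O2, aq. NaOH, THF, 0 °C) should give 4,5,6-trimethoxybenzene-1,3-diol F5. Double O-methylation of F5 (MeI, K2CO3, acetone, reflux) returns 3.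

**Further compounds**
F1 | step 10 | 5-iodo-2-methoxy-1,3-bis(methoxymethoxy)benzene | COCOc1cc(I)cc(OCOC)c1OC
F2 | step 10 | bis[6,7,8-trimethoxy-5-(methoxymethoxy)-4-oxo-4H-chromen-2-yl]zinc | COCOc1c(OC)c(OC)c(OC)c2oc([Zn]c3cc(=O)c4c(OCOC)c(OC)c(OC)c(OC)c4o3)cc(=O)c12
F3 | step 3 | 2,3,4,5,6-pentamethoxyphenyllithium | [Li]c1c(OC)c(OC)c(OC)c(OC)c1OC
F4 | step 2 | 2,2'-(4,5,6-trimethoxy-1,3-phenylene)bis(4,4,5,5-tetramethyl-1,3,2-dioxaborolane) | COc1c(B2OC(C)(C)C(C)(C)O2)cc(B2OC(C)(C)C(C)(C)O2)c(OC)c1OC
F5 | step 2 | 4,5,6-trimethoxybenzene-1,3-diol | COc1c(O)cc(O)c(OC)c1OC
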